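Abbreviations: TIPS = triisopropylsilyl, TIPSO = triisopropylsilyloxy, Tr = trityl (triphenylmethyl). Ring positions follow benzofuran numbering (O1, C2, C3, C3a, C4–C7, C7a; ring A = C3a–C7a). In the open-chain precursors the propane chain is numbered from the carbinol carbon (C1), and the fluoroarene carbons carry primes (C1′ bears the chain, C2′ the fluorine).

## Analysis of the target

Target 35 is a 2,3-dihydrobenzofuran whose ring A carries hydroxyl groups at C4 and C6 and a 2-(4-hydroxyphenyl)acryloyl group at C7, and is free only at C5. C2 bears a 4-hydroxyphenyl group and C3 a 2,4-dihydroxybenzoyl group. The two stereocentres are adjacent, C2 (R) and C3 (R), with the aryl and aroyl groups trans on the five-membered ring. C3–H is α to a ketone, benzylic and β to the ring oxygen, so base can epimerise it or open the ring by β-elimination of O1, which would also erase C2. The α-methylene ketone at C7 is a Michael acceptor placed next to the C6 phenol. Together with the benzylic C2–O1 bond it rules out hydrogenolysis, strong Lewis acids and basic deprotection of the six phenols. The hard part is ring A: five of its six positions are substituted, with two different carbon substituents (C3a and C7) and three oxygens, and the C7 acyl group has to be placed against the equally activated C5. The strategy rests on O1 at C7a and the ketone carbon at C7 being neighbours, with the C6 oxygen beside C7. A C7–C7a aryne can therefore take up the ring oxygen at C7a and a one-carbon electrophile at C7 in a single operation, which fixes the substitution of ring A by mechanism.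

## Retrosynthetic reasoning

**35 ⇒ 34.** The last operation is cleavage of six aryl O–Si bonds. Silyl ethers are the only phenol protection that can be removed without reduction, strong acid or strong base. The forward step must free the phenols without letting the C6 phenoxide add to the methylene ketone.

**34 ⇒ 33.** Both ketones are traced back to secondary alcohols, so the C7 methylene ketone and the C3 aryl ketone appear together in one oxidation at the penultimate stage. The Michael acceptor and the most acidic form of C3–H are thereby kept out of every organometallic step.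

**33 ⇒ 29 + 32 (from 31, from 30).** The bond between the C3 carbinol carbon and the resorcinol ring is cut; aryl Grignard reagent 32 adds to aldehyde 29. Cutting here leaves C3 as a CH stereocentre that is already in place. The forward step needs addition to win over enolisation of the α-aryl aldehyde.

**29 ⇒ 28.** The C3 aldehyde comes from the primary alcohol of diol 28. The C7 aldehyde of 22 is consumed before the C3 aldehyde is made, so two aldehydes are never present together and no aryl nucleophile has to choose between them. The forward step must oxidise the primary alcohol and spare the hindered secondary allylic alcohol.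

**28 ⇒ 22 + 26 (via 27; 26 from 24, from 23).** The bond between the C7 carbinol carbon and the vinyl carbon is cut. Alkenylchromium reagent 27 is used because it tolerates the free primary hydroxyl of 22 and is not basic.

**22 ⇒ 21.** The primary alcohol is unmasked from its trityl ether. This is done while C7 is still an aldehyde, because the later allylic alcohol on the trioxygenated ring would ionise in acid.

**21 ⇒ 16 (key disconnection).** O1–C7a and the C7–CHO bond are cut together. Forward, the fluoroarene of 16 is metalated next to fluorine, fluoride is lost to give the C7–C7a aryne, the C1 alkoxide closes the dihydrofuran ring at C7a, and the C7 carbanion is formylated. The primary oxygen carries a trityl group and not a silyl group. A silyl group could move to the neighbouring lithium alkoxide and release a second oxygen nucleophile, which would reach the same aryne carbon through an equally sized ring.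

**16 ⇒ 15 ⇒ 14 ⇒ 9 + 11 (11 from 10).** The C1–C2 bond of the chain (the later C2–C3 bond) is cut as an auxiliary-controlled syn-aldol between imide 9 and aldehyde 11. This one step sets both stereocentres. The syn relationship of 14 becomes the trans relationship of the ring, because ring closure in the key step breaks no bond at either centre.

**9 ⇒ 6 + 7; 6 ⇒ 4 ⇒ 2 (via 3) ⇒ 1.** The arylacetic acid 6 comes from a two-carbon arm placed ortho to fluorine by metalation of 2. The symmetry of 1 makes both positions next to fluorine equivalent, so no regiochemical question arises.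

## Alternatives that were turned down

**Alternative 1:** Both bonds of the C7 carbonyl carbon are cut. A palladium-catalysed carbonylative Stille coupling would join the C7 iodide A1 of a benzylated trans core with the α-styrylstannane A2 and deliver the hexa-O-benzyl ether A3 of 35 in one step.
- In its favour: it is convergent and makes the enone at the ketone oxidation level without carbinol oxidations. On this point it is stronger than the chosen route, which needs four operations between 22 and 34.
- Against it: A1 already holds the C3 aryl ketone with its acidic C3–H and must survive heating with a palladium catalyst. Oxidative addition and acyl transfer at an iodide flanked by two ortho oxygens on an electron-rich ring are slow, so direct coupling without carbonyl insertion and destannylation compete.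
- The route to A1 needs iodination at C7 against C5, and both positions lie between two oxygens.
- The six benzyl ethers of A3 cannot be removed: hydrogenolysis would reduce the methylene ketone and cleave the benzylic C2–O1 bond, and boron halides would attack the enone.
- In comparison, the chosen strategy places the C7 carbon by the mechanism of ring formation and uses fluoride-labile protection throughout.

**Alternative 2:** The C3–C3a bond is formed by an oxidative 1,2-shift. The (R)-flavanone A4 would be treated with a hypervalent iodine oxidant in an orthoformate/acid medium; ring A migrates, the pyranone contracts, and the trans ester A5 results.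
- In its favour: it is the shortest entry to the trans dihydrobenzofuran core and starts from a flavanone that already holds ring A, O1 and the C2 aryl group. On step count to the core it is stronger than the chosen route.
- Against it: A4 is the unnatural enantiomer and can racemise through the chalcone under the acid of the key step. On an electron-rich flavanone, migration of the C2 aryl group and dehydrogenation compete with ring contraction.
- A5 has no carbon at C7. A later acylation would have to distinguish C7 from C5 without any handle.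
- The ester must be turned into an aryl ketone by an organometallic reagent next to the acidic C3–H, and the benzyl ethers raise the same deprotection problem as in alternative 1.
- In comparison, the chosen strategy draws its stereocentres from an auxiliary aldol that cannot racemise and installs the C7 carbon regiospecifically.

**Alternative 3:** The C2–C3 bond is formed by carbene C–H insertion. The diazo ketone A7, built on the isoflavone genistein A6, would lose nitrogen on a chiral dirhodium carboxylate and insert into a benzylic C–H of the neighbouring 4-siloxybenzyl ether, giving the chromone-fused dihydrofuran A8.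
- In its favour: the stereocontrol is catalytic. A6 supplies ring A, the C7 carbonyl carbon and the enone aryl group. The enone stays masked as the chromone until the end, which is stronger than the chosen route, where the enone must survive the final desilylation.
- Against it: attaching the aroyl-diazomethyl group at C6 of A6 against C8 is long and unselective. The carbene sits between two ortho oxygens, so ylide formation at the ether oxygen followed by a benzyl shift competes with insertion. The insertion usually gives the cis ring, so C3 must be equilibrated through an enol that can also open the ring.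
- Unmasking A8 requires conjugate reduction of the chromone and a ring opening that runs against the normal direction, since 2-hydroxyaryl methylene ketones close to chromanones.
- In comparison, the chosen strategy makes the methylene ketone directly by oxidation and fixes both stereocentres before the ring is closed.

Key step: step 9

Remark: the carbinol carbons created in steps 13 and 16 are formed without control and carried as epimer mixtures, because both become carbonyl carbons in step 17.

## Route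

Step 1
Reactants: 1 5-fluororesorcinol
Product: 2 1-fluoro-3,5-bis(triisopropylsilyloxy)benzene
Conditions: TIPSCl (2.4 equiv), imidazole, DMF, 0 °C to rt
Reagents that add atoms: triisopropylsilyl chloride (TIPSCl), CC(C)[Si](Cl)(C(C)C)C(C)C
Why: Standard silylation of phenols; TIPS ethers withstand organolithium bases and later screen the ring position between them.

Step 2
Reactants: 2 1-fluoro-3,5-bis(triisopropylsilyloxy)benzene
Product: 4 2-[2-fluoro-4,6-bis(triisopropylsilyloxy)phenyl]ethanol, via aryllithium 3 (not isolated)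
Conditions: s-BuLi (1.1 equiv), THF, −78 °C; ethylene oxide, BF3·OEt2, −78 °C; aq. NaHCO3
Reagents that add atoms: ethylene oxide, C1CO1
Why: Directed ortho-lithiation: fluorine acidifies its ortho C–H and the position between the two siloxy groups is screened, so metalation should occur next to fluorine, where the aryllithium does not yet lose LiF at −78 °C. Lewis-acid-promoted epoxide opening then installs the two-carbon arm at that temperature.

Step 3
Reactants: 4 2-[2-fluoro-4,6-bis(triisopropylsilyloxy)phenyl]ethanol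
Product: 6 2-[2-fluoro-4,6-bis(triisopropylsilyloxy)phenyl]acetic acid, via arylacetaldehyde 5 (not isolated)
Conditions: TEMPO (2,2,6,6-tetramethylpiperidin-1-oxyl, 0.2 equiv), PhI(OAc)2 (2.5 equiv), MeCN/H2O 1:1, rt
Reagents that add atoms: water, O
Why: Nitroxyl-catalysed oxidation of a primary alcohol through the aldehyde hydrate to the acid; the weakly acidic medium leaves aryl silyl ethers intact.

Step 4
Reactants: 6 2-[2-fluoro-4,6-bis(triisopropylsilyloxy)phenyl]acetic acid; 7 (R)-4-benzyl-2-oxazolidinone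
Product: 9 (R)-4-benzyl-3-{2-[2-fluoro-4,6-bis(triisopropylsilyloxy)phenyl]acetyl}oxazolidin-2-one, via mixed pivalic anhydride 8 (not isolated)
Conditions: PivCl, Et3N, THF, −20 °C; then 7, LiCl, −20 °C to rt
Reagents that add atoms: none
Why: N-acylation of the oxazolidinone through the mixed anhydride; the nucleophile attacks the less hindered arylacetyl carbonyl.

Step 5
Reactants: 10 4-hydroxybenzaldehyde
Product: 11 4-(triisopropylsilyloxy)benzaldehyde
Conditions: TIPSCl, imidazole, DMF, rt
Reagents that add atoms: triisopropylsilyl chloride (TIPSCl), CC(C)[Si](Cl)(C(C)C)C(C)C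
Why: Standard phenol silylation.

Step 6
Reactants: 9 (R)-4-benzyl-3-{2-[2-fluoro-4,6-bis(triisopropylsilyloxy)phenyl]acetyl}oxazolidin-2-one; 11 4-(triisopropylsilyloxy)benzaldehyde
Product: 14 (R)-4-benzyl-3-{(2R,3R)-2-[2-fluoro-4,6-bis(triisopropylsilyloxy)phenyl]-3-hydroxy-3-[4-(triisopropylsilyloxy)phenyl]propanoyl}oxazolidin-2-one, via boron enolate 12 (not isolated), via boron aldolate 13 (not isolated)
Conditions: Bu2BOTf (1.2 equiv), iPr2NEt (1.4 equiv), CH2Cl2, −78 to 0 °C; 11, −78 to 0 °C; pH 7 buffer, MeOH, 30% H2O2, 0 °C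
Reagents that add atoms: none
Why: Evans syn-aldol: the Z-boron enolate reacts through a closed chair (Zimmerman–Traxler) transition state in which the benzyl group of the (R)-auxiliary blocks one enolate face. This should give the (2R,3R) syn adduct and thereby set both stereocentres of the target (carbinol carbon becomes C2, α-carbon becomes C3).

Step 7
Reactants: 14 (R)-4-benzyl-3-{(2R,3R)-2-[2-fluoro-4,6-bis(triisopropylsilyloxy)phenyl]-3-hydroxy-3-[4-(triisopropylsilyloxy)phenyl]propanoyl}oxazolidin-2-one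
Product: 15 (1R,2S)-2-[2-fluoro-4,6-bis(triisopropylsilyloxy)phenyl]-1-[4-(triisopropylsilyloxy)phenyl]propane-1,3-diol
Conditions: LiBH4 (2 equiv), H2O (1.1 equiv), Et2O/THF, 0 °C
Reagents that add atoms: none
Why: Reductive cleavage of the N-acyl oxazolidinone to the primary alcohol with release of the auxiliary. No stereocentre is touched; the descriptor at C2 changes only because the priorities change.

Step 8
Reactants: 15 (1R,2S)-2-[2-fluoro-4,6-bis(triisopropylsilyloxy)phenyl]-1-[4-(triisopropylsilyloxy)phenyl]propane-1,3-diol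
Product: 16 (1R,2S)-2-[2-fluoro-4,6-bis(triisopropylsilyloxy)phenyl]-1-[4-(triisopropylsilyloxy)phenyl]-3-(trityloxy)propan-1-ol
Conditions: TrCl (1.3 equiv), Et3N, 4-(dimethylamino)pyridine (0.1 equiv), CH2Cl2, rt to 40 °C
Reagents that add atoms: trityl chloride, ClC(c1ccccc1)(c1ccccc1)c1ccccc1
Why: Tritylation is selective for the primary hydroxyl on steric grounds. The trityl ether is inert to lithium amides and cannot migrate to the neighbouring alkoxide in step 9.

Step 9
Reactants: 16 (1R,2S)-2-[2-fluoro-4,6-bis(triisopropylsilyloxy)phenyl]-1-[4-(triisopropylsilyloxy)phenyl]-3-(trityloxy)propan-1-ol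
Product: 21 (2R,3S)-trans-4,6-bis(triisopropylsilyloxy)-2-[4-(triisopropylsilyloxy)phenyl]-3-(trityloxymethyl)-2,3-dihydrobenzofuran-7-carbaldehyde, via dilithio species 17 (not isolated), via aryne alkoxide 18 (not isolated), via C7 aryllithium 19 (not isolated), via hemiaminal alkoxide 20 (not isolated)
Conditions: LiTMP (3.2 equiv, from 2,2,6,6-tetramethylpiperidine and n-BuLi), THF, −78 °C, then −78 to −25 °C; recool to −78 °C, DMF (6 equiv), to 0 °C; aq. NH4Cl
Reagents that add atoms: N,N-dimethylformamide, CN(C)C=O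
Why: LiTMP first forms the lithium alkoxide and then removes the only ring proton ortho to fluorine (C3′–H) to give 17; the other ring proton lies between two TIPS ethers and is screened. On warming, 17 loses LiF to give the C7–C7a aryne 18 (benzofuran numbering). The alkoxide, held three atoms from C7a, adds in the ring plane in a 5-exo closure that forms O1–C7a and the dihydrofuran ring; C7 is out of reach of this tether, and the inductively withdrawing C6 siloxy group beside the developing carbanion favours the same regiochemistry. The resulting aryllithium 19 is captured by DMF as the tetrahedral adduct 20, which releases the C7 aldehyde on work-up (C7–C bond). No stereocentre is created: the carbinol C–O bond is not broken, so C2 and C3 keep the configuration set in step 6 and the syn aldol relationship becomes the trans arrangement on the ring. The closest known reaction type is the cyclisation of tethered alkoxides or amides onto arynes generated from haloarenes with lithium amide bases, followed by electrophilic quench of the new aryllithium. The hindered amide base adds only slowly to arynes, so the intramolecular alkoxide should win, and the trityl ether keeps the primary oxygen from competing.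

Step 10
Reactants: 21 (2R,3S)-trans-4,6-bis(triisopropylsilyloxy)-2-[4-(triisopropylsilyloxy)phenyl]-3-(trityloxymethyl)-2,3-dihydrobenzofuran-7-carbaldehyde
Product: 22 (2R,3S)-trans-3-(hydroxymethyl)-4,6-bis(triisopropylsilyloxy)-2-[4-(triisopropylsilyloxy)phenyl]-2,3-dihydrobenzofuran-7-carbaldehyde
Conditions: AcOH/THF/H2O 4:1:1, 45 °C
Reagents that add atoms: none
Why: Acid-catalysed detritylation by ionisation to the trityl cation; aryl TIPS ethers, the aldehyde and the dihydrobenzofuran are stable to warm aqueous acetic acid.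

Step 11
Reactants: 23 4′-hydroxyacetophenone
Product: 24 1-[4-(triisopropylsilyloxy)phenyl]ethanone
Conditions: TIPSCl, imidazole, DMF, rt
Reagents that add atoms: triisopropylsilyl chloride (TIPSCl), CC(C)[Si](Cl)(C(C)C)C(C)C
Why: Standard phenol silylation.

Step 12
Reactants: 24 1-[4-(triisopropylsilyloxy)phenyl]ethanone
Product: 26 1-[4-(triisopropylsilyloxy)phenyl]vinyl trifluoromethanesulfonate, via potassium enolate 25 (not isolated)
Conditions: KHMDS (1.05 equiv), THF, −78 °C; PhNTf2, −78 to 0 °C
Reagents that add atoms: N-phenylbis(trifluoromethanesulfonimide), O=S(=O)(N(c1ccccc1)S(=O)(=O)C(F)(F)F)C(F)(F)F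
Why: Enol triflate formation by O-sulfonylation of the potassium enolate of a methyl ketone, which can enolise in one direction only.

Step 13
Reactants: 22 (2R,3S)-trans-3-(hydroxymethyl)-4,6-bis(triisopropylsilyloxy)-2-[4-(triisopropylsilyloxy)phenyl]-2,3-dihydrobenzofuran-7-carbaldehyde; 26 1-[4-(triisopropylsilyloxy)phenyl]vinyl trifluoromethanesulfonate
Product: 28 1-{(2R,3S)-trans-3-(hydroxymethyl)-4,6-bis(triisopropylsilyloxy)-2-[4-(triisopropylsilyloxy)phenyl]-2,3-dihydrobenzofuran-7-yl}-2-[4-(triisopropylsilyloxy)phenyl]prop-2-en-1-ol (both carbinol epimers), via alkenylchromium reagent 27 (not isolated)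
Conditions: 26 (3 equiv), CrCl2 (6 equiv), NiCl2 (2 mol %), degassed DMF, rt
Reagents that add atoms: none
Why: Nozaki–Hiyama–Kishi reaction: zerovalent nickel inserts into the C–O bond of the enol triflate, the alkenyl group passes to trivalent chromium (27), and this non-basic reagent adds to the aldehyde while tolerating the free primary hydroxyl. The new carbinol centre is not controlled and need not be.

Step 14
Reactants: 28 1-{(2R,3S)-trans-3-(hydroxymethyl)-4,6-bis(triisopropylsilyloxy)-2-[4-(triisopropylsilyloxy)phenyl]-2,3-dihydrobenzofuran-7-yl}-2-[4-(triisopropylsilyloxy)phenyl]prop-2-en-1-ol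
Product: 29 (2R,3R)-trans-7-{1-hydroxy-2-[4-(triisopropylsilyloxy)phenyl]prop-2-en-1-yl}-4,6-bis(triisopropylsilyloxy)-2-[4-(triisopropylsilyloxy)phenyl]-2,3-dihydrobenzofuran-3-carbaldehyde (both carbinol epimers)
Conditions: [Cu(MeCN)4]OTf (10 mol %), 2,2′-bipyridine (10 mol %), TEMPO (10 mol %), N-methylimidazole (20 mol %), air, MeCN, rt
Reagents that add atoms: none
Why: Aerobic copper/nitroxyl oxidation is selective for unhindered primary alcohols; the secondary alcohol lies between a doubly ortho-substituted ring and an α-aryl vinyl group and should not be accepted by the bulky nitroxyl. The near-neutral medium spares the acid-sensitive allylic alcohol and the C3 stereocentre.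

Step 15
Reactants: 30 4-bromoresorcinol
Product: 31 1-bromo-2,4-bis(triisopropylsilyloxy)benzene
Conditions: TIPSCl (2.5 equiv), imidazole, 4-(dimethylamino)pyridine (0.1 equiv), DMF, 40 °C
Reagents that add atoms: triisopropylsilyl chloride (TIPSCl), CC(C)[Si](Cl)(C(C)C)C(C)C
Why: Standard phenol silylation; gentle warming serves the hydroxyl next to bromine.

Step 16
Reactants: 29 (2R,3R)-trans-7-{1-hydroxy-2-[4-(triisopropylsilyloxy)phenyl]prop-2-en-1-yl}-4,6-bis(triisopropylsilyloxy)-2-[4-(triisopropylsilyloxy)phenyl]-2,3-dihydrobenzofuran-3-carbaldehyde; 31 1-bromo-2,4-bis(triisopropylsilyloxy)benzene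
Product: 33 1-{(2R,3S)-trans-3-{[2,4-bis(triisopropylsilyloxy)phenyl](hydroxy)methyl}-4,6-bis(triisopropylsilyloxy)-2-[4-(triisopropylsilyloxy)phenyl]-2,3-dihydrobenzofuran-7-yl}-2-[4-(triisopropylsilyloxy)phenyl]prop-2-en-1-ol (mixture of carbinol epimers), via arylmagnesium bromide 32 (not isolated)
Conditions: 31, Mg, LiCl, THF, rt; then 29, LaCl3·2LiCl (1 equiv), THF, −40 to 0 °C (3 equiv of 32); aq. NH4Cl
Reagents that add atoms: none
Why: Grignard addition to an aldehyde: the first equivalent converts the free hydroxyl into its magnesium alkoxide and further reagent adds to the formyl group. The lanthanum salt raises the electrophilicity of the carbonyl and suppresses enolisation of the α-aryl aldehyde; the new carbinol centre is not controlled and becomes a ketone.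

Step 17
Reactants: 33 1-{(2R,3S)-trans-3-{[2,4-bis(triisopropylsilyloxy)phenyl](hydroxy)methyl}-4,6-bis(triisopropylsilyloxy)-2-[4-(triisopropylsilyloxy)phenyl]-2,3-dihydrobenzofuran-7-yl}-2-[4-(triisopropylsilyloxy)phenyl]prop-2-en-1-ol
Product: 34 1-{(2R,3R)-trans-3-[2,4-bis(triisopropylsilyloxy)benzoyl]-4,6-bis(triisopropylsilyloxy)-2-[4-(triisopropylsilyloxy)phenyl]-2,3-dihydrobenzofuran-7-yl}-2-[4-(triisopropylsilyloxy)phenyl]prop-2-en-1-one
Conditions: Dess–Martin periodinane (4 equiv), NaHCO3, CH2Cl2, 0 °C to rt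
Reagents that add atoms: none
Why: Dess–Martin oxidation converts both hindered secondary alcohols into ketones under buffered, non-basic conditions, so the aryl ketone at C3 and the methylene ketone at C7 appear in one operation and the trans C3 centre is not exposed to base.

Step 18
Reactants: 34 1-{(2R,3R)-trans-3-[2,4-bis(triisopropylsilyloxy)benzoyl]-4,6-bis(triisopropylsilyloxy)-2-[4-(triisopropylsilyloxy)phenyl]-2,3-dihydrobenzofuran-7-yl}-2-[4-(triisopropylsilyloxy)phenyl]prop-2-en-1-one
Product: 35 1-[(2R,3R)-3-(2,4-dihydroxybenzoyl)-4,6-dihydroxy-2-(4-hydroxyphenyl)-2,3-dihydrobenzofuran-7-yl]-2-(4-hydroxyphenyl)prop-2-en-1-one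
Conditions: TBAF (8 equiv), AcOH (10 equiv), THF, 0 °C
Reagents that add atoms: none
Why: Fluoride-induced cleavage of the six aryl silyl ethers. Acetic acid keeps the medium from turning basic, so the freed C6 phenol should not add to the methylene ketone and C3 should not be deprotonated.

## Compound list

1 | 5-fluororesorcinol | Oc1cc(O)cc(F)c1 | starting material
2 | 1-fluoro-3,5-bis(triisopropylsilyloxy)benzene | Fc1cc(O[Si](C(C)C)(C(C)C)C(C)C)cc(O[Si](C(C)C)(C(C)C)C(C)C)c1 | intermediate
3 | [2-fluoro-4,6-bis(triisopropylsilyloxy)phenyl]lithium | [Li]c1c(F)cc(O[Si](C(C)C)(C(C)C)C(C)C)cc1O[Si](C(C)C)(C(C)C)C(C)C | intermediate (not isolated)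
4 | 2-[2-fluoro-4,6-bis(triisopropylsilyloxy)phenyl]ethanol | OCCc1c(F)cc(O[Si](C(C)C)(C(C)C)C(C)C)cc1O[Si](C(C)C)(C(C)C)C(C)C | intermediate
5 | 2-[2-fluoro-4,6-bis(triisopropylsilyloxy)phenyl]acetaldehyde | O=CCc1c(F)cc(O[Si](C(C)C)(C(C)C)C(C)C)cc1O[Si](C(C)C)(C(C)C)C(C)C | intermediate (not isolated)
6 | 2-[2-fluoro-4,6-bis(triisopropylsilyloxy)phenyl]acetic acid | OC(=O)Cc1c(F)cc(O[Si](C(C)C)(C(C)C)C(C)C)cc1O[Si](C(C)C)(C(C)C)C(C)C | intermediate
7 | (R)-4-benzyl-2-oxazolidinone | O=C1N[C@H](Cc2ccccc2)CO1 | starting material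
8 | mixed anhydride of 6 with pivalic acid | CC(C)(C)C(=O)OC(=O)Cc1c(F)cc(O[Si](C(C)C)(C(C)C)C(C)C)cc1O[Si](C(C)C)(C(C)C)C(C)C | intermediate (not isolated)
9 | (R)-4-benzyl-3-{2-[2-fluoro-4,6-bis(triisopropylsilyloxy)phenyl]acetyl}oxazolidin-2-one | O=C(Cc1c(F)cc(O[Si](C(C)C)(C(C)C)C(C)C)cc1O[Si](C(C)C)(C(C)C)C(C)C)N1C(=O)OC[C@H]1Cc1ccccc1 | intermediate
10 | 4-hydroxybenzaldehyde | O=Cc1ccc(O)cc1 | starting material
11 | 4-(triisopropylsilyloxy)benzaldehyde | O=Cc1ccc(O[Si](C(C)C)(C(C)C)C(C)C)cc1 | intermediate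
12 | (Z)-dibutylboron enolate of 9 | CCCCB(CCCC)O/C(=C\c1c(F)cc(O[Si](C(C)C)(C(C)C)C(C)C)cc1O[Si](C(C)C)(C(C)C)C(C)C)N1C(=O)OC[C@H]1Cc1ccccc1 | intermediate (not isolated)
13 | O-dibutylboryl derivative (boron aldolate) of 14 | CCCCB(CCCC)O[C@@H](c1ccc(O[Si](C(C)C)(C(C)C)C(C)C)cc1)[C@@H](c1c(F)cc(O[Si](C(C)C)(C(C)C)C(C)C)cc1O[Si](C(C)C)(C(C)C)C(C)C)C(=O)N1C(=O)OC[C@H]1Cc1ccccc1 | intermediate (not isolated)
14 | (R)-4-benzyl-3-{(2R,3R)-2-[2-fluoro-4,6-bis(triisopropylsilyloxy)phenyl]-3-hydroxy-3-[4-(triisopropylsilyloxy)phenyl]propanoyl}oxazolidin-2-one (syn) | O[C@@H](c1ccc(O[Si](C(C)C)(C(C)C)C(C)C)cc1)[C@@H](c1c(F)cc(O[Si](C(C)C)(C(C)C)C(C)C)cc1O[Si](C(C)C)(C(C)C)C(C)C)C(=O)N1C(=O)OC[C@H]1Cc1ccccc1 | intermediate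
15 | (1R,2S)-2-[2-fluoro-4,6-bis(triisopropylsilyloxy)phenyl]-1-[4-(triisopropylsilyloxy)phenyl]propane-1,3-diol | O[C@@H](c1ccc(O[Si](C(C)C)(C(C)C)C(C)C)cc1)[C@@H](c1c(F)cc(O[Si](C(C)C)(C(C)C)C(C)C)cc1O[Si](C(C)C)(C(C)C)C(C)C)CO | intermediate
16 | (1R,2S)-2-[2-fluoro-4,6-bis(triisopropylsilyloxy)phenyl]-1-[4-(triisopropylsilyloxy)phenyl]-3-(trityloxy)propan-1-ol | O[C@@H](c1ccc(O[Si](C(C)C)(C(C)C)C(C)C)cc1)[C@@H](c1c(F)cc(O[Si](C(C)C)(C(C)C)C(C)C)cc1O[Si](C(C)C)(C(C)C)C(C)C)COC(c1ccccc1)(c1ccccc1)c1ccccc1 | intermediate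
17 | lithium alkoxide of 16 lithiated at C3′ (between fluorine and the C4′ siloxy group) | [Li]O[C@@H](c1ccc(O[Si](C(C)C)(C(C)C)C(C)C)cc1)[C@@H](c1c(F)c([Li])c(O[Si](C(C)C)(C(C)C)C(C)C)cc1O[Si](C(C)C)(C(C)C)C(C)C)COC(c1ccccc1)(c1ccccc1)c1ccccc1 | intermediate (not isolated)
18 | C2′–C3′ aryne (later C7a–C7) bearing the lithium alkoxide | [Li]O[C@@H](c1ccc(O[Si](C(C)C)(C(C)C)C(C)C)cc1)[C@@H](C1=C(O[Si](C(C)C)(C(C)C)C(C)C)C=C(O[Si](C(C)C)(C(C)C)C(C)C)C#C1)COC(c1ccccc1)(c1ccccc1)c1ccccc1 | intermediate (not isolated)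
19 | (2R,3S)-trans-7-lithio-4,6-bis(triisopropylsilyloxy)-2-[4-(triisopropylsilyloxy)phenyl]-3-(trityloxymethyl)-2,3-dihydrobenzofuran | [Li]c1c(O[Si](C(C)C)(C(C)C)C(C)C)cc(O[Si](C(C)C)(C(C)C)C(C)C)c2c1O[C@@H](c1ccc(O[Si](C(C)C)(C(C)C)C(C)C)cc1)[C@@H]2COC(c1ccccc1)(c1ccccc1)c1ccccc1 | intermediate (not isolated)
20 | lithium α-(dimethylamino)alkoxide formed from 19 and DMF | [Li]OC(N(C)C)c1c(O[Si](C(C)C)(C(C)C)C(C)C)cc(O[Si](C(C)C)(C(C)C)C(C)C)c2c1O[C@@H](c1ccc(O[Si](C(C)C)(C(C)C)C(C)C)cc1)[C@@H]2COC(c1ccccc1)(c1ccccc1)c1ccccc1 | intermediate (not isolated)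
21 | (2R,3S)-trans-4,6-bis(triisopropylsilyloxy)-2-[4-(triisopropylsilyloxy)phenyl]-3-(trityloxymethyl)-2,3-dihydrobenzofuran-7-carbaldehyde | O=Cc1c(O[Si](C(C)C)(C(C)C)C(C)C)cc(O[Si](C(C)C)(C(C)C)C(C)C)c2c1O[C@@H](c1ccc(O[Si](C(C)C)(C(C)C)C(C)C)cc1)[C@@H]2COC(c1ccccc1)(c1ccccc1)c1ccccc1 | intermediate
22 | (2R,3S)-trans-3-(hydroxymethyl)-4,6-bis(triisopropylsilyloxy)-2-[4-(triisopropylsilyloxy)phenyl]-2,3-dihydrobenzofuran-7-carbaldehyde | O=Cc1c(O[Si](C(C)C)(C(C)C)C(C)C)cc(O[Si](C(C)C)(C(C)C)C(C)C)c2c1O[C@@H](c1ccc(O[Si](C(C)C)(C(C)C)C(C)C)cc1)[C@@H]2CO | intermediate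
23 | 4′-hydroxyacetophenone | CC(=O)c1ccc(O)cc1 | starting material
24 | 1-[4-(triisopropylsilyloxy)phenyl]ethanone | CC(=O)c1ccc(O[Si](C(C)C)(C(C)C)C(C)C)cc1 | intermediate
25 | potassium enolate of 24 | C=C(O[K])c1ccc(O[Si](C(C)C)(C(C)C)C(C)C)cc1 | intermediate (not isolated)
26 | 1-[4-(triisopropylsilyloxy)phenyl]vinyl trifluoromethanesulfonate | C=C(OS(=O)(=O)C(F)(F)F)c1ccc(O[Si](C(C)C)(C(C)C)C(C)C)cc1 | intermediate
27 | {1-[4-(triisopropylsilyloxy)phenyl]vinyl}chromium dichloride (trivalent chromium) | C=C([Cr](Cl)Cl)c1ccc(O[Si](C(C)C)(C(C)C)C(C)C)cc1 | intermediate (not isolated)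
28 | 1-{(2R,3S)-trans-3-(hydroxymethyl)-4,6-bis(triisopropylsilyloxy)-2-[4-(triisopropylsilyloxy)phenyl]-2,3-dihydrobenzofuran-7-yl}-2-[4-(triisopropylsilyloxy)phenyl]prop-2-en-1-ol, both carbinol epimers | C=C(C(O)c1c(O[Si](C(C)C)(C(C)C)C(C)C)cc(O[Si](C(C)C)(C(C)C)C(C)C)c2c1O[C@@H](c1ccc(O[Si](C(C)C)(C(C)C)C(C)C)cc1)[C@@H]2CO)c1ccc(O[Si](C(C)C)(C(C)C)C(C)C)cc1 | intermediate
29 | (2R,3R)-trans-7-{1-hydroxy-2-[4-(triisopropylsilyloxy)phenyl]prop-2-en-1-yl}-4,6-bis(triisopropylsilyloxy)-2-[4-(triisopropylsilyloxy)phenyl]-2,3-dihydrobenzofuran-3-carbaldehyde, both carbinol epimers | C=C(C(O)c1c(O[Si](C(C)C)(C(C)C)C(C)C)cc(O[Si](C(C)C)(C(C)C)C(C)C)c2c1O[C@@H](c1ccc(O[Si](C(C)C)(C(C)C)C(C)C)cc1)[C@@H]2C=O)c1ccc(O[Si](C(C)C)(C(C)C)C(C)C)cc1 | intermediate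
30 | 4-bromoresorcinol | Oc1ccc(Br)c(O)c1 | starting material
31 | 1-bromo-2,4-bis(triisopropylsilyloxy)benzene | Brc1ccc(O[Si](C(C)C)(C(C)C)C(C)C)cc1O[Si](C(C)C)(C(C)C)C(C)C | intermediate
32 | [2,4-bis(triisopropylsilyloxy)phenyl]magnesium bromide | Br[Mg]c1ccc(O[Si](C(C)C)(C(C)C)C(C)C)cc1O[Si](C(C)C)(C(C)C)C(C)C | intermediate (not isolated)
33 | 1-{(2R,3S)-trans-3-{[2,4-bis(triisopropylsilyloxy)phenyl](hydroxy)methyl}-4,6-bis(triisopropylsilyloxy)-2-[4-(triisopropylsilyloxy)phenyl]-2,3-dihydrobenzofuran-7-yl}-2-[4-(triisopropylsilyloxy)phenyl]prop-2-en-1-ol, mixture of carbinol epimers | C=C(C(O)c1c(O[Si](C(C)C)(C(C)C)C(C)C)cc(O[Si](C(C)C)(C(C)C)C(C)C)c2c1O[C@@H](c1ccc(O[Si](C(C)C)(C(C)C)C(C)C)cc1)[C@@H]2C(O)c1ccc(O[Si](C(C)C)(C(C)C)C(C)C)cc1O[Si](C(C)C)(C(C)C)C(C)C)c1ccc(O[Si](C(C)C)(C(C)C)C(C)C)cc1 | intermediate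
34 | 1-{(2R,3R)-trans-3-[2,4-bis(triisopropylsilyloxy)benzoyl]-4,6-bis(triisopropylsilyloxy)-2-[4-(triisopropylsilyloxy)phenyl]-2,3-dihydrobenzofuran-7-yl}-2-[4-(triisopropylsilyloxy)phenyl]prop-2-en-1-one (hexakis-O-TIPS ether of the target) | C=C(C(=O)c1c(O[Si](C(C)C)(C(C)C)C(C)C)cc(O[Si](C(C)C)(C(C)C)C(C)C)c2c1O[C@@H](c1ccc(O[Si](C(C)C)(C(C)C)C(C)C)cc1)[C@@H]2C(=O)c1ccc(O[Si](C(C)C)(C(C)C)C(C)C)cc1O[Si](C(C)C)(C(C)C)C(C)C)c1ccc(O[Si](C(C)C)(C(C)C)C(C)C)cc1 | intermediate
35 | 1-[(2R,3R)-3-(2,4-dihydroxybenzoyl)-4,6-dihydroxy-2-(4-hydroxyphenyl)-2,3-dihydrobenzofuran-7-yl]-2-(4-hydroxyphenyl)prop-2-en-1-one (CNP0162111.1) | C=C(C(=O)c1c(O)cc(O)c2c1O[C@@H](c1ccc(O)cc1)[C@@H]2C(=O)c1ccc(O)cc1O)c1ccc(O)cc1 | target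

## Step count and least certain steps

Total: 18 steps. Longest linear sequence: 14 steps (steps 1, 2, 3, 4, 6, 7, 8, 9, 10, 13, 14, 16, 17, 18). Steps 5, 11, 12 and 15 prepare the three coupling partners.

**Step 9 (key step).**
- Metalation may stay incomplete, because the proton beside fluorine also sits next to a TIPS ether that screens it from the bulky amide.
- After ring closure, the C6 silyl group may shift from oxygen to the C7 carbanion during warming, or the carbanion may be protonated by the amine before the formamide is added.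
- Formylation of the doubly flanked aryllithium may be incomplete.
- Fallback: the two bonds are made in the opposite order by addition–elimination, without an aryne. From 16, N-bromosuccinimide in MeCN at 0 °C should brominate the only position of ring A that is activated by both oxygens and not enclosed by two TIPS ethers, giving (1R,2S)-2-[3-bromo-2-fluoro-4,6-bis(triisopropylsilyloxy)phenyl]-1-[4-(triisopropylsilyloxy)phenyl]-3-(trityloxy)propan-1-ol F1. n-BuLi (2.1 equiv) at −78 °C forms the alkoxide and exchanges bromine for lithium, which gives the dilithio species 17 without any deprotonation. DMF at −78 °C, quenched cold before LiF is lost, should give (1R,2S)-2-[2-fluoro-3-formyl-4,6-bis(triisopropylsilyloxy)phenyl]-1-[4-(triisopropylsilyloxy)phenyl]-3-(trityloxy)propan-1-ol F2. KHMDS in THF at 0 °C should then close O1–C7a by intramolecular nucleophilic aromatic substitution, since the fluorine is now activated by the ortho formyl group and both siloxy groups are meta to it. This returns to 21.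

**Step 13.**
- The weakly nucleophilic alkenylchromium reagent may add too slowly to an aldehyde that is deactivated by three oxygen donors and flanked on both sides. Reductive dimerisation or hydrolysis of the electron-rich enol triflate would then take over.
- Fallback: from 24, condensation with 2,4,6-triisopropylbenzenesulfonyl hydrazide gives 1-[4-(triisopropylsilyloxy)phenyl]ethanone 2,4,6-triisopropylbenzenesulfonylhydrazone F3. n-BuLi (2 equiv, −78 to 0 °C, Shapiro reaction) gives {1-[4-(triisopropylsilyloxy)phenyl]vinyl}lithium F4. Three equivalents of F4 are added at −78 °C to 22, the first being consumed by the hydroxyl. This returns to 28.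

**Step 14.**
- Oxidation may also occur at the secondary allylic alcohol, or the new aldehyde may enolise, with epimerisation at C3 or β-elimination of O1.
- Fallback: the order of events is changed so that no selective oxidation is needed. From 22, Dess–Martin oxidation gives (2R,3R)-trans-4,6-bis(triisopropylsilyloxy)-2-[4-(triisopropylsilyloxy)phenyl]-2,3-dihydrobenzofuran-3,7-dicarbaldehyde F5. One equivalent of 32 at −78 °C should add to the aliphatic C3 formyl group, because the C7 formyl group is doubly ortho-substituted and deactivated by three oxygen donors. This gives (2R,3S)-trans-3-{[2,4-bis(triisopropylsilyloxy)phenyl](hydroxy)methyl}-4,6-bis(triisopropylsilyloxy)-2-[4-(triisopropylsilyloxy)phenyl]-2,3-dihydrobenzofuran-7-carbaldehyde F6. Dess–Martin oxidation gives (2R,3R)-trans-3-[2,4-bis(triisopropylsilyloxy)benzoyl]-4,6-bis(triisopropylsilyloxy)-2-[4-(triisopropylsilyloxy)phenyl]-2,3-dihydrobenzofuran-7-carbaldehyde F7. The aldehyde-selective Nozaki–Hiyama–Kishi reaction with 26 (CrCl2, catalytic NiCl2) leaves the ketone untouched and gives {(2R,3R)-trans-7-{1-hydroxy-2-[4-(triisopropylsilyloxy)phenyl]prop-2-en-1-yl}-4,6-bis(triisopropylsilyloxy)-2-[4-(triisopropylsilyloxy)phenyl]-2,3-dihydrobenzofuran-3-yl}[2,4-bis(triisopropylsilyloxy)phenyl]methanone F8. A last Dess–Martin oxidation returns to 34. The price is an addition that must choose between two aldehydes.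

**Step 16.**
- The basic Grignard reagent may deprotonate the α-aryl aldehyde instead of adding to it. That would epimerise C3 and open the dihydrofuran ring by β-elimination of the aryloxide.
- Fallback: a non-basic organochromium addition replaces the Grignard addition. From 31, bromine–lithium exchange with n-BuLi at −78 °C and quench with iodine gives 1-iodo-2,4-bis(triisopropylsilyloxy)benzene F9. CrCl2 with catalytic NiCl2 in DMF couples F9 with 29 through an arylchromium reagent of trivalent chromium. This returns to 33.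

**Step 18.**
- The freed C6 phenol may add to the methylene ketone and close a chromanone ring.
- Base may epimerise or open the ring at C3.
- Cleavage of the hindered silyl ethers may stay incomplete under the buffered conditions that the first two problems demand.
- Fallback: the enone is masked during desilylation. From 34, thiophenol with catalytic Et3N adds to the enone and gives 1-{(2R,3R)-trans-3-[2,4-bis(triisopropylsilyloxy)benzoyl]-4,6-bis(triisopropylsilyloxy)-2-[4-(triisopropylsilyloxy)phenyl]-2,3-dihydrobenzofuran-7-yl}-3-(phenylthio)-2-[4-(triisopropylsilyloxy)phenyl]propan-1-one F10, which has no Michael acceptor. Buffered fluoride then gives 1-[(2R,3R)-3-(2,4-dihydroxybenzoyl)-4,6-dihydroxy-2-(4-hydroxyphenyl)-2,3-dihydrobenzofuran-7-yl]-2-(4-hydroxyphenyl)-3-(phenylthio)propan-1-one F11. NaIO4 in aqueous methanol at 0 °C oxidises sulfur to give 1-[(2R,3R)-3-(2,4-dihydroxybenzoyl)-4,6-dihydroxy-2-(4-hydroxyphenyl)-2,3-dihydrobenzofuran-7-yl]-2-(4-hydroxyphenyl)-3-(phenylsulfinyl)propan-1-one F12. Gentle warming eliminates the sulfoxide in a syn elimination and returns to 35.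

## Further compounds

F1 | step 9 | (1R,2S)-2-[3-bromo-2-fluoro-4,6-bis(triisopropylsilyloxy)phenyl]-1-[4-(triisopropylsilyloxy)phenyl]-3-(trityloxy)propan-1-ol | O[C@@H](c1ccc(O[Si](C(C)C)(C(C)C)C(C)C)cc1)[C@@H](c1c(F)c(Br)c(O[Si](C(C)C)(C(C)C)C(C)C)cc1O[Si](C(C)C)(C(C)C)C(C)C)COC(c1ccccc1)(c1ccccc1)c1ccccc1
F2 | step 9 | (1R,2S)-2-[2-fluoro-3-formyl-4,6-bis(triisopropylsilyloxy)phenyl]-1-[4-(triisopropylsilyloxy)phenyl]-3-(trityloxy)propan-1-ol | O[C@@H](c1ccc(O[Si](C(C)C)(C(C)C)C(C)C)cc1)[C@@H](c1c(F)c(C=O)c(O[Si](C(C)C)(C(C)C)C(C)C)cc1O[Si](C(C)C)(C(C)C)C(C)C)COC(c1ccccc1)(c1ccccc1)c1ccccc1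
F3 | step 13 | 1-[4-(triisopropylsilyloxy)phenyl]ethanone 2,4,6-triisopropylbenzenesulfonylhydrazone | CC(=NNS(=O)(=O)c1c(C(C)C)cc(C(C)C)cc1C(C)C)c1ccc(O[Si](C(C)C)(C(C)C)C(C)C)cc1
F4 | step 13 | {1-[4-(triisopropylsilyloxy)phenyl]vinyl}lithium | C=C([Li])c1ccc(O[Si](C(C)C)(C(C)C)C(C)C)cc1
F5 | step 14 | (2R,3R)-trans-4,6-bis(triisopropylsilyloxy)-2-[4-(triisopropylsilyloxy)phenyl]-2,3-dihydrobenzofuran-3,7-dicarbaldehyde | O=Cc1c(O[Si](C(C)C)(C(C)C)C(C)C)cc(O[Si](C(C)C)(C(C)C)C(C)C)c2c1O[C@@H](c1ccc(O[Si](C(C)C)(C(C)C)C(C)C)cc1)[C@@H]2C=O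
F6 | step 14 | (2R,3S)-trans-3-{[2,4-bis(triisopropylsilyloxy)phenyl](hydroxy)methyl}-4,6-bis(triisopropylsilyloxy)-2-[4-(triisopropylsilyloxy)phenyl]-2,3-dihydrobenzofuran-7-carbaldehyde, carbinol epimers | O=Cc1c(O[Si](C(C)C)(C(C)C)C(C)C)cc(O[Si](C(C)C)(C(C)C)C(C)C)c2c1O[C@@H](c1ccc(O[Si](C(C)C)(C(C)C)C(C)C)cc1)[C@@H]2C(O)c1ccc(O[Si](C(C)C)(C(C)C)C(C)C)cc1O[Si](C(C)C)(C(C)C)C(C)C
F7 | step 14 | (2R,3R)-trans-3-[2,4-bis(triisopropylsilyloxy)benzoyl]-4,6-bis(triisopropylsilyloxy)-2-[4-(triisopropylsilyloxy)phenyl]-2,3-dihydrobenzofuran-7-carbaldehyde | O=Cc1c(O[Si](C(C)C)(C(C)C)C(C)C)cc(O[Si](C(C)C)(C(C)C)C(C)C)c2c1O[C@@H](c1ccc(O[Si](C(C)C)(C(C)C)C(C)C)cc1)[C@@H]2C(=O)c1ccc(O[Si](C(C)C)(C(C)C)C(C)C)cc1O[Si](C(C)C)(C(C)C)C(C)C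
F8 | step 14 | {(2R,3R)-trans-7-{1-hydroxy-2-[4-(triisopropylsilyloxy)phenyl]prop-2-en-1-yl}-4,6-bis(triisopropylsilyloxy)-2-[4-(triisopropylsilyloxy)phenyl]-2,3-dihydrobenzofuran-3-yl}[2,4-bis(triisopropylsilyloxy)phenyl]methanone, carbinol epimers | C=C(C(O)c1c(O[Si](C(C)C)(C(C)C)C(C)C)cc(O[Si](C(C)C)(C(C)C)C(C)C)c2c1O[C@@H](c1ccc(O[Si](C(C)C)(C(C)C)C(C)C)cc1)[C@@H]2C(=O)c1ccc(O[Si](C(C)C)(C(C)C)C(C)C)cc1O[Si](C(C)C)(C(C)C)C(C)C)c1ccc(O[Si](C(C)C)(C(C)C)C(C)C)cc1
F9 | step 16 | 1-iodo-2,4-bis(triisopropylsilyloxy)benzene | Ic1ccc(O[Si](C(C)C)(C(C)C)C(C)C)cc1O[Si](C(C)C)(C(C)C)C(C)C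
F10 | step 18 | 1-{(2R,3R)-trans-3-[2,4-bis(triisopropylsilyloxy)benzoyl]-4,6-bis(triisopropylsilyloxy)-2-[4-(triisopropylsilyloxy)phenyl]-2,3-dihydrobenzofuran-7-yl}-3-(phenylthio)-2-[4-(triisopropylsilyloxy)phenyl]propan-1-one, epimers at the new centre | O=C(C(CSc1ccccc1)c1ccc(O[Si](C(C)C)(C(C)C)C(C)C)cc1)c1c(O[Si](C(C)C)(C(C)C)C(C)C)cc(O[Si](C(C)C)(C(C)C)C(C)C)c2c1O[C@@H](c1ccc(O[Si](C(C)C)(C(C)C)C(C)C)cc1)[C@@H]2C(=O)c1ccc(O[Si](C(C)C)(C(C)C)C(C)C)cc1O[Si](C(C)C)(C(C)C)C(C)C
F11 | step 18 | 1-[(2R,3R)-3-(2,4-dihydroxybenzoyl)-4,6-dihydroxy-2-(4-hydroxyphenyl)-2,3-dihydrobenzofuran-7-yl]-2-(4-hydroxyphenyl)-3-(phenylthio)propan-1-one | O=C(C(CSc1ccccc1)c1ccc(O)cc1)c1c(O)cc(O)c2c1O[C@@H](c1ccc(O)cc1)[C@@H]2C(=O)c1ccc(O)cc1O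
F12 | step 18 | 1-[(2R,3R)-3-(2,4-dihydroxybenzoyl)-4,6-dihydroxy-2-(4-hydroxyphenyl)-2,3-dihydrobenzofuran-7-yl]-2-(4-hydroxyphenyl)-3-(phenylsulfinyl)propan-1-one | O=C(C(CS(=O)c1ccccc1)c1ccc(O)cc1)c1c(O)cc(O)c2c1O[C@@H](c1ccc(O)cc1)[C@@H]2C(=O)c1ccc(O)cc1O
A1 | alternative 1 | {(2R,3R)-trans-4,6-bis(benzyloxy)-2-[4-(benzyloxy)phenyl]-7-iodo-2,3-dihydrobenzofuran-3-yl}[2,4-bis(benzyloxy)phenyl]methanone | Ic1c(OCc3ccccc3)cc(OCc3ccccc3)c2c1O[C@@H](c1ccc(OCc3ccccc3)cc1)[C@@H]2C(=O)c1ccc(OCc3ccccc3)cc1OCc1ccccc1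
A2 | alternative 1 | tributyl{1-[4-(benzyloxy)phenyl]vinyl}stannane | C=C([Sn](CCCC)(CCCC)CCCC)c1ccc(OCc2ccccc2)cc1
A3 | alternative 1 | hexa-O-benzyl ether of 35 | C=C(C(=O)c1c(OCc3ccccc3)cc(OCc3ccccc3)c2c1O[C@@H](c1ccc(OCc3ccccc3)cc1)[C@@H]2C(=O)c1ccc(OCc3ccccc3)cc1OCc1ccccc1)c1ccc(OCc2ccccc2)cc1
A4 | alternative 2 | (2R)-5,7-bis(benzyloxy)-2-[4-(benzyloxy)phenyl]chroman-4-one | O=C1C[C@H](c2ccc(OCc3ccccc3)cc2)Oc2cc(OCc3ccccc3)cc(OCc3ccccc3)c12
A5 | alternative 2 | methyl (2R,3R)-trans-4,6-bis(benzyloxy)-2-[4-(benzyloxy)phenyl]-2,3-dihydrobenzofuran-3-carboxylate | c1c(OCc3ccccc3)cc(OCc3ccccc3)c2c1O[C@@H](c1ccc(OCc3ccccc3)cc1)[C@@H]2C(=O)OC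
A6 | alternative 3 | genistein (5,7,4′-trihydroxyisoflavone) | O=c1c(-c2ccc(O)cc2)coc2cc(O)cc(O)c12
A7 | alternative 3 | 6-{2-[2,4-bis(triisopropylsilyloxy)phenyl]-1-diazo-2-oxoethyl}-7-(triisopropylsilyloxy)-3-[4-(triisopropylsilyloxy)phenyl]-5-{[4-(triisopropylsilyloxy)benzyl]oxy}chromen-4-one | O=c1c(-c2ccc(O[Si](C(C)C)(C(C)C)C(C)C)cc2)coc2cc(O[Si](C(C)C)(C(C)C)C(C)C)c(C(=[N+]=[N-])C(=O)c3ccc(O[Si](C(C)C)(C(C)C)C(C)C)cc3O[Si](C(C)C)(C(C)C)C(C)C)c(OCc3ccc(O[Si](C(C)C)(C(C)C)C(C)C)cc3)c12
A8 | alternative 3 | silyl-protected trans-2-aryl-3-aroyl-dihydrofuran fused to the isoflavone | O=c1c(-c2ccc(O[Si](C(C)C)(C(C)C)C(C)C)cc2)coc2cc(O[Si](C(C)C)(C(C)C)C(C)C)c3c(c12)O[C@@H](c1ccc(O[Si](C(C)C)(C(C)C)C(C)C)cc1)[C@@H]3C(=O)c1ccc(O[Si](C(C)C)(C(C)C)C(C)C)cc1O[Si](C(C)C)(C(C)C)C(C)C
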